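The cyclohexene ring C3a–C4–C5–C6=C7–C7a of the hexahydroindene core is read as a Diels–Alder retron. Everything rests on cutting C3a–C7a and C4–C5 at once, which unravels both rings to an acyclic (2E,7E,9E,11E)-dodecatetraenal: an α-ethyl enal dienophile joined through a three-carbon tether (future C3–C2–C1, C2 held as a silyl ether) to the inner diene of a styryl triene. The intramolecular cycloaddition closes both rings and sets C3a, C7a and the vicinal quaternary centres C4 and C5 in one operation, steered by the tether stereocentres made by Evans aldol and anti-selective hydroboration. Aldehyde oxidation, desilylation and alcohol oxidation then give the keto acid.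

Key step: step 10

Remark on the chemistry: ylide 12 is taken as a purchasable stabilised ylide, like its lower homologue 10. Ring compounds carry 2,3,3a,4,5,7a-hexahydro-1H-indene locants; open-chain compounds carry their own chain locants.

Step 1
Reactants: 1 (4R)-4-benzyl-3-propanoyl-1,3-oxazolidin-2-one; 2 2-ethylprop-2-enal
Product: 4 (4R)-4-benzyl-3-[(2R,3R)-3-hydroxy-2-methyl-4-methylidenehexanoyl]-1,3-oxazolidin-2-one, via (Z)-dibutylboron enolate 3 (not isolated)
Conditions: Bu2BOTf, i-Pr2NEt, CH2Cl2, −78 to 0 °C; then 2, −78 to 0 °C; then pH 7 buffer, MeOH, H2O2, 0 °C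
Reagents that add atoms: dibutylboron triflate, CCCCB(CCCC)OS(=O)(=O)C(F)(F)F (boron held only in 3)
Why: Evans syn-aldol reaction: the (Z)-boron enolate 3 adds through a Zimmerman–Traxler chair on the face away from the benzyl group, which should set the 2R,3R syn pair (the methyl-bearing centre becomes C3 of the target; the carbinol is later oxidised).

Step 2
Reactants: 4 (4R)-4-benzyl-3-[(2R,3R)-3-hydroxy-2-methyl-4-methylidenehexanoyl]-1,3-oxazolidin-2-one
Product: 5 (2R,3R)-3-hydroxy-N-methoxy-N,2-dimethyl-4-methylidenehexanamide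
Conditions: MeNH(OMe)·HCl, AlMe3, THF, −20 to 0 °C
Reagents that add atoms: N,O-dimethylhydroxylamine hydrochloride, CNOC.Cl
Why: Weinreb transamidation by the aluminium amide made in the flask, assisted by the free β-hydroxyl, exchanges the auxiliary for a group that survives the chain building; no stereocentre is touched.

Step 3
Reactants: 5 (2R,3R)-3-hydroxy-N-methoxy-N,2-dimethyl-4-methylidenehexanamide
Product: 6 (2R,3R)-3-[(tert-butyldimethylsilyl)oxy]-N-methoxy-N,2-dimethyl-4-methylidenehexanamide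
Conditions: TBSOTf, 2,6-lutidine, CH2Cl2, −78 to 0 °C
Reagents that add atoms: tert-butyldimethylsilyl triflate, CC(C)(C)[Si](C)(C)OS(=O)(=O)C(F)(F)F
Why: Silyl ether protection of the secondary alcohol with the reactive triflate; the bulky ether is also the control element of the next step.

Step 4
Reactants: 6 (2R,3R)-3-[(tert-butyldimethylsilyl)oxy]-N-methoxy-N,2-dimethyl-4-methylidenehexanamide
Product: 8 (2R,3S,4S)-3-[(tert-butyldimethylsilyl)oxy]-4-(hydroxymethyl)-N-methoxy-N,2-dimethylhexanamide, via alkyl-9-BBN borane 7 (not isolated)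
Conditions: 9-BBN-H, THF, 0 °C to rt; then NaOH, H2O2, 0 °C
Reagents that add atoms: 9-borabicyclo[3.3.1]nonane, [H]B1C2CCCC1CCC2 (boron held only in 7); hydrogen peroxide, OO
Why: Hydroboration–oxidation of the 1,1-disubstituted alkene: in the conformer with the allylic C–H eclipsing the alkene (A(1,3) strain) the borane adds anti-Markovnikov to the face opposite the C2 chain, which should give the 3,4-anti product and so set C4 (C1 of the target) 1,3-anti to the methyl-bearing centre.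

Step 5
Reactants: 8 (2R,3S,4S)-3-[(tert-butyldimethylsilyl)oxy]-4-(hydroxymethyl)-N-methoxy-N,2-dimethylhexanamide
Product: 9 (2R,3S,4R)-3-[(tert-butyldimethylsilyl)oxy]-4-formyl-N-methoxy-N,2-dimethylhexanamide
Conditions: Dess–Martin periodinane, NaHCO3, CH2Cl2, 0 °C to rt
Reagents that add atoms: none
Why: Dess–Martin oxidation under buffered, non-basic conditions should give the α-branched aldehyde without epimerisation (the 4R label is only a priority change).

Step 6
Reactants: 9 (2R,3S,4R)-3-[(tert-butyldimethylsilyl)oxy]-4-formyl-N-methoxy-N,2-dimethylhexanamide; 10 2-(triphenylphosphoranylidene)propanal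
Product: 11 (2R,3S,4S,5E)-3-[(tert-butyldimethylsilyl)oxy]-4-ethyl-N-methoxy-N,2,6-trimethyl-7-oxohept-5-enamide
Conditions: toluene, 90 °C
Reagents that add atoms: none
Why: Wittig olefination with a formyl-stabilised ylide, whose reversible addition should give the (E)-trisubstituted enal.

Step 7
Reactants: 11 (2R,3S,4S,5E)-3-[(tert-butyldimethylsilyl)oxy]-4-ethyl-N-methoxy-N,2,6-trimethyl-7-oxohept-5-enamide; 12 2-(triphenylphosphoranylidene)butanal
Product: 13 (2R,3S,4S,5E,7E)-3-[(tert-butyldimethylsilyl)oxy]-4,8-diethyl-N-methoxy-N,2,6-trimethyl-9-oxonona-5,7-dienamide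
Conditions: toluene, 110 °C
Reagents that add atoms: none
Why: A second Wittig olefination with the α-ethyl formyl ylide extends the enal to the (5E,7E)-dienal, again E-selective for a stabilised ylide.

Step 8
Reactants: 13 (2R,3S,4S,5E,7E)-3-[(tert-butyldimethylsilyl)oxy]-4,8-diethyl-N-methoxy-N,2,6-trimethyl-9-oxonona-5,7-dienamide; 14 diethyl benzylphosphonate
Product: 15 (2R,3S,4S,5E,7E,9E)-3-[(tert-butyldimethylsilyl)oxy]-4,8-diethyl-N-methoxy-N,2,6-trimethyl-10-phenyldeca-5,7,9-trienamide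
Conditions: 14, KN(SiMe3)2, THF, −78 °C; then 13, −78 to 0 °C
Reagents that add atoms: none
Why: Horner–Wadsworth–Emmons olefination with the benzylphosphonate anion should give the (E)-styryl alkene; the aldehyde is far more electrophilic than the Weinreb amide.

Step 9
Reactants: 15 (2R,3S,4S,5E,7E,9E)-3-[(tert-butyldimethylsilyl)oxy]-4,8-diethyl-N-methoxy-N,2,6-trimethyl-10-phenyldeca-5,7,9-trienamide
Product: 16 (2R,3S,4S,5E,7E,9E)-3-[(tert-butyldimethylsilyl)oxy]-4,8-diethyl-2,6-dimethyl-10-phenyldeca-5,7,9-trienal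
Conditions: i-Bu2AlH, THF, −78 °C; then aqueous potassium sodium tartrate
Reagents that add atoms: none
Why: Weinreb amide reduction: hydride addition stops at the aldehyde level because the N-methoxy chelate does not collapse before work-up, and the α-stereocentre is untouched at −78 °C.

Step 10
Reactants: 16 (2R,3S,4S,5E,7E,9E)-3-[(tert-butyldimethylsilyl)oxy]-4,8-diethyl-2,6-dimethyl-10-phenyldeca-5,7,9-trienal; 12 2-(triphenylphosphoranylidene)butanal
Product: 18 (1S,2R,3S,3aR,4R,5S,7aR)-2-[(tert-butyldimethylsilyl)oxy]-1,4,5-triethyl-3,7-dimethyl-5-[(E)-2-phenylethenyl]-2,3,3a,4,5,7a-hexahydro-1H-indene-4-carbaldehyde, via tetraenal 17 (not isolated)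
Conditions: 12 (slight excess), toluene, 90 °C; then dilution with toluene, BHT, 115 °C, sealed tube
Reagents that add atoms: none
Why: Wittig olefination of 16 gives the (2E)-enal 17, which on further heating should undergo a concerted, asynchronous, normal-demand [4+2] cycloaddition between its enal C2=C3 and the inner diene C7=C8–C9=C10; the closest known class is the tandem Wittig/type 1 intramolecular Diels–Alder reaction of 1,3,8-nonatrienes. The cyclohexene closes by suprafacial union of the two π-systems (chain bonds C2–C10 and C3–C7), and the cyclopentane closes in the fused mode because the three-atom tether joins the proximal termini C3 and C7. The vicinal quaternary centres C4 and C5 of the indene follow from the E geometry of the dienophile and of the C9=C10 alkene (ethyls cis, formyl cis to styryl), and the trans ring fusion C3a/C7a from the formyl-endo transition state, in which the flat formyl group, not the α-ethyl group, lies under the methyl-bearing diene. The absolute sense comes from the tether: the C4 methyl and C6 ethyl of 17 sit pseudo-equatorial with their allylic hydrogens eclipsing the alkenes (A(1,3) strain), and their 1,3-anti relationship is matched only with the trans-fused transition state on one π-face. Regiochemistry (inner, not outer, diene) is secured by the tether length, and dilution with near-stoichiometric ylide should suppress bimolecular cycloaddition and a second olefination.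

Step 11
Reactants: 18 (1S,2R,3S,3aR,4R,5S,7aR)-2-[(tert-butyldimethylsilyl)oxy]-1,4,5-triethyl-3,7-dimethyl-5-[(E)-2-phenylethenyl]-2,3,3a,4,5,7a-hexahydro-1H-indene-4-carbaldehyde
Product: 19 (1S,2R,3S,3aR,4R,5S,7aR)-2-[(tert-butyldimethylsilyl)oxy]-1,4,5-triethyl-3,7-dimethyl-5-[(E)-2-phenylethenyl]-2,3,3a,4,5,7a-hexahydro-1H-indene-4-carboxylic acid
Conditions: NaClO2, NaH2PO4, 2-methylbut-2-ene, t-BuOH/H2O, rt
Reagents that add atoms: sodium chlorite, [Na+].[O-]Cl=O
Why: Pinnick oxidation converts the hindered, non-enolisable aldehyde to the acid; the alkene scavenger protects the trisubstituted and styryl double bonds from hypochlorous acid.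

Step 12
Reactants: 19 (1S,2R,3S,3aR,4R,5S,7aR)-2-[(tert-butyldimethylsilyl)oxy]-1,4,5-triethyl-3,7-dimethyl-5-[(E)-2-phenylethenyl]-2,3,3a,4,5,7a-hexahydro-1H-indene-4-carboxylic acid
Product: 20 (1S,2R,3S,3aR,4R,5S,7aR)-1,4,5-triethyl-2-hydroxy-3,7-dimethyl-5-[(E)-2-phenylethenyl]-2,3,3a,4,5,7a-hexahydro-1H-indene-4-carboxylic acid
Conditions: HF·pyridine, pyridine, THF, 0 °C to rt
Reagents that add atoms: none
Why: Fluoride-mediated silyl ether cleavage driven by Si–F bond formation; buffered HF·pyridine should be mild enough to leave the alkene/acid pair untouched.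

Step 13
Reactants: 20 (1S,2R,3S,3aR,4R,5S,7aR)-1,4,5-triethyl-2-hydroxy-3,7-dimethyl-5-[(E)-2-phenylethenyl]-2,3,3a,4,5,7a-hexahydro-1H-indene-4-carboxylic acid
Product: 21 (1S,3S,3aR,4R,5S,7aR)-1,4,5-triethyl-3,7-dimethyl-2-oxo-5-[(E)-2-phenylethenyl]-2,3,3a,4,5,7a-hexahydro-1H-indene-4-carboxylic acid
Conditions: Dess–Martin periodinane, CH2Cl2, rt
Reagents that add atoms: none
Why: Dess–Martin oxidation of the secondary alcohol to the cyclopentanone; both α-centres already hold the all-trans arrangement expected to be the thermodynamic one, so enolisation should not erode them.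

Compound list
1 | (4R)-4-benzyl-3-propanoyl-1,3-oxazolidin-2-one | CCC(=O)N1[C@H](Cc2ccccc2)COC1=O | starting material
2 | 2-ethylprop-2-enal | C=C(CC)C=O | starting material
3 | (4R)-4-benzyl-3-[(1Z)-1-[(dibutylboranyl)oxy]prop-1-en-1-yl]-1,3-oxazolidin-2-one | C/C=C(\OB(CCCC)CCCC)N1[C@H](Cc2ccccc2)COC1=O | intermediate
4 | (4R)-4-benzyl-3-[(2R,3R)-3-hydroxy-2-methyl-4-methylidenehexanoyl]-1,3-oxazolidin-2-one | C=C(CC)[C@H](O)[C@@H](C)C(=O)N1[C@H](Cc2ccccc2)COC1=O | intermediate
5 | (2R,3R)-3-hydroxy-N-methoxy-N,2-dimethyl-4-methylidenehexanamide | C=C(CC)[C@H](O)[C@@H](C)C(=O)N(C)OC | intermediate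
6 | (2R,3R)-3-[(tert-butyldimethylsilyl)oxy]-N-methoxy-N,2-dimethyl-4-methylidenehexanamide | C=C(CC)[C@H](O[Si](C)(C)C(C)(C)C)[C@@H](C)C(=O)N(C)OC | intermediate
7 | (2R,3S,4R)-4-[(9-borabicyclo[3.3.1]nonan-9-yl)methyl]-3-[(tert-butyldimethylsilyl)oxy]-N-methoxy-N,2-dimethylhexanamide | CC[C@@H](CB1C2CCCC1CCC2)[C@H](O[Si](C)(C)C(C)(C)C)[C@@H](C)C(=O)N(C)OC | intermediate
8 | (2R,3S,4S)-3-[(tert-butyldimethylsilyl)oxy]-4-(hydroxymethyl)-N-methoxy-N,2-dimethylhexanamide | CC[C@@H](CO)[C@H](O[Si](C)(C)C(C)(C)C)[C@@H](C)C(=O)N(C)OC | intermediate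
9 | (2R,3S,4R)-3-[(tert-butyldimethylsilyl)oxy]-4-formyl-N-methoxy-N,2-dimethylhexanamide | CC[C@@H](C=O)[C@H](O[Si](C)(C)C(C)(C)C)[C@@H](C)C(=O)N(C)OC | intermediate
10 | 2-(triphenylphosphoranylidene)propanal | CC(C=O)=P(c1ccccc1)(c1ccccc1)c1ccccc1 | starting material
11 | (2R,3S,4S,5E)-3-[(tert-butyldimethylsilyl)oxy]-4-ethyl-N-methoxy-N,2,6-trimethyl-7-oxohept-5-enamide | CC[C@@H](/C=C(C)/C=O)[C@H](O[Si](C)(C)C(C)(C)C)[C@@H](C)C(=O)N(C)OC | intermediate
12 | 2-(triphenylphosphoranylidene)butanal | CCC(C=O)=P(c1ccccc1)(c1ccccc1)c1ccccc1 | starting material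
13 | (2R,3S,4S,5E,7E)-3-[(tert-butyldimethylsilyl)oxy]-4,8-diethyl-N-methoxy-N,2,6-trimethyl-9-oxonona-5,7-dienamide | CC[C@@H](/C=C(C)/C=C(CC)/C=O)[C@H](O[Si](C)(C)C(C)(C)C)[C@@H](C)C(=O)N(C)OC | intermediate
14 | diethyl benzylphosphonate | CCOP(=O)(Cc1ccccc1)OCC | starting material
15 | (2R,3S,4S,5E,7E,9E)-3-[(tert-butyldimethylsilyl)oxy]-4,8-diethyl-N-methoxy-N,2,6-trimethyl-10-phenyldeca-5,7,9-trienamide | CC[C@@H](/C=C(C)/C=C(CC)/C=C/c1ccccc1)[C@H](O[Si](C)(C)C(C)(C)C)[C@@H](C)C(=O)N(C)OC | intermediate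
16 | (2R,3S,4S,5E,7E,9E)-3-[(tert-butyldimethylsilyl)oxy]-4,8-diethyl-2,6-dimethyl-10-phenyldeca-5,7,9-trienal | CC[C@@H](/C=C(C)/C=C(CC)/C=C/c1ccccc1)[C@H](O[Si](C)(C)C(C)(C)C)[C@@H](C)C=O | intermediate
17 | (2E,4S,5R,6S,7E,9E,11E)-5-[(tert-butyldimethylsilyl)oxy]-2,6,10-triethyl-4,8-dimethyl-12-phenyldodeca-2,7,9,11-tetraenal | CC[C@@H](/C=C(C)/C=C(CC)/C=C/c1ccccc1)[C@H](O[Si](C)(C)C(C)(C)C)[C@@H](C)/C=C(CC)/C=O | intermediate
18 | (1S,2R,3S,3aR,4R,5S,7aR)-2-[(tert-butyldimethylsilyl)oxy]-1,4,5-triethyl-3,7-dimethyl-5-[(E)-2-phenylethenyl]-2,3,3a,4,5,7a-hexahydro-1H-indene-4-carbaldehyde | CC[C@@H]1[C@H](O[Si](C)(C)C(C)(C)C)[C@@H](C)[C@H]2[C@H]1C(C)=C[C@@](/C=C/c1ccccc1)(CC)[C@]2(CC)C=O | intermediate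
19 | (1S,2R,3S,3aR,4R,5S,7aR)-2-[(tert-butyldimethylsilyl)oxy]-1,4,5-triethyl-3,7-dimethyl-5-[(E)-2-phenylethenyl]-2,3,3a,4,5,7a-hexahydro-1H-indene-4-carboxylic acid | CC[C@@H]1[C@H](O[Si](C)(C)C(C)(C)C)[C@@H](C)[C@H]2[C@H]1C(C)=C[C@@](/C=C/c1ccccc1)(CC)[C@]2(CC)C(=O)O | intermediate
20 | (1S,2R,3S,3aR,4R,5S,7aR)-1,4,5-triethyl-2-hydroxy-3,7-dimethyl-5-[(E)-2-phenylethenyl]-2,3,3a,4,5,7a-hexahydro-1H-indene-4-carboxylic acid | CC[C@@H]1[C@H](O)[C@@H](C)[C@H]2[C@H]1C(C)=C[C@@](/C=C/c1ccccc1)(CC)[C@]2(CC)C(=O)O | intermediate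
21 | (1S,3S,3aR,4R,5S,7aR)-1,4,5-triethyl-3,7-dimethyl-2-oxo-5-[(E)-2-phenylethenyl]-2,3,3a,4,5,7a-hexahydro-1H-indene-4-carboxylic acid | CC[C@@H]1C(=O)[C@@H](C)[C@H]2[C@H]1C(C)=C[C@@](/C=C/c1ccccc1)(CC)[C@]2(CC)C(=O)O | target

Total step count: 13. Longest linear sequence: 13 steps (1 to 21).

Steps most likely to fail

Step 10. The one-pot olefination–cycloaddition may suffer from a second olefination of the intermediate enal by residual ylide, or from competing exo (cis-fused) cycloaddition at 115 °C. The fallback sets out from 16 and comes back at 18; it installs the dienophile at the ester level and runs the cycloaddition cold under Lewis-acid activation. Wittig reaction of 16 with ethyl 2-(triphenylphosphoranylidene)butanoate (toluene, 60 °C) should give ethyl (2E,4S,5R,6S,7E,9E,11E)-5-[(tert-butyldimethylsilyl)oxy]-2,6,10-triethyl-4,8-dimethyl-12-phenyldodeca-2,7,9,11-tetraenoate F1, too poor a dienophile to cyclise at that temperature. Reduction with i-Bu2AlH (CH2Cl2, −78 °C) gives (2E,4S,5R,6S,7E,9E,11E)-5-[(tert-butyldimethylsilyl)oxy]-2,6,10-triethyl-4,8-dimethyl-12-phenyldodeca-2,7,9,11-tetraen-1-ol F2, and MnO2 (CH2Cl2, rt) gives tetraenal 17 in isolated form. Me2AlCl (CH2Cl2, −78 to −30 °C) should then promote the endo-selective intramolecular Diels–Alder reaction to 18.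

Step 4. Borane addition to the 1,1-disubstituted alkene may show poor facial selectivity, which would spoil the 1,3-anti relationship on which the cycloaddition depends. The fallback sets out from 1 and comes back at 8; it sets this centre by auxiliary control before the aldol instead of by substrate control after it. Commercial (4R)-4-benzyl-3-butanoyl-1,3-oxazolidin-2-one is benzyloxymethylated (TiCl4, i-Pr2NEt, benzyl chloromethyl ether, CH2Cl2, 0 °C) to (4R)-4-benzyl-3-[(2S)-2-[(benzyloxy)methyl]butanoyl]-1,3-oxazolidin-2-one F3. LiBH4 (THF/MeOH, 0 °C) gives (2R)-2-[(benzyloxy)methyl]butan-1-ol F4, and Dess–Martin periodinane gives (2S)-2-[(benzyloxy)methyl]butanal F5. Boron enolate 3, made from 1 as in step 1, should add to F5 in the matched anti-Felkin sense to give (4R)-4-benzyl-3-[(2R,3S,4S)-4-[(benzyloxy)methyl]-3-hydroxy-2-methylhexanoyl]-1,3-oxazolidin-2-one F6. Weinreb transamidation as in step 2 gives (2R,3S,4S)-4-[(benzyloxy)methyl]-3-hydroxy-N-methoxy-N,2-dimethylhexanamide F7, and silylation as in step 3 gives (2R,3S,4S)-4-[(benzyloxy)methyl]-3-[(tert-butyldimethylsilyl)oxy]-N-methoxy-N,2-dimethylhexanamide F8. Hydrogenolysis (H2, Pd/C, EtOAc), which leaves the Weinreb amide intact, delivers 8.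

Step 7. Olefination of the hindered enal by the α-ethyl ylide may be sluggish, so that thermal decomposition or double homologation competes. The fallback sets out from 11 and comes back at 15 (it also bypasses step 8); it builds the triene by cross-coupling. Dibromo-olefination of 11 (CBr4, PPh3, CH2Cl2, 0 °C) gives (2R,3S,4S,5E)-8,8-dibromo-3-[(tert-butyldimethylsilyl)oxy]-4-ethyl-N-methoxy-N,2,6-trimethylocta-5,7-dienamide F9. Trans-selective Suzuki–Miyaura coupling with (E)-2-phenylethenylboronic acid (Pd2(dba)3, tri(2-furyl)phosphine, Cs2CO3, dioxane/H2O, 60 °C) should replace the bromine trans to the chain and give (2R,3S,4S,5E,7Z,9E)-8-bromo-3-[(tert-butyldimethylsilyl)oxy]-4-ethyl-N-methoxy-N,2,6-trimethyl-10-phenyldeca-5,7,9-trienamide F10. Negishi coupling with Et2Zn (Pd(P(t-Bu)3)2, THF, rt) with retention then gives 15.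

Further compounds
F1 | step 10 | ethyl (2E,4S,5R,6S,7E,9E,11E)-5-[(tert-butyldimethylsilyl)oxy]-2,6,10-triethyl-4,8-dimethyl-12-phenyldodeca-2,7,9,11-tetraenoate | CC[C@@H](/C=C(C)/C=C(CC)/C=C/c1ccccc1)[C@H](O[Si](C)(C)C(C)(C)C)[C@@H](C)/C=C(CC)/C(=O)OCC
F2 | step 10 | (2E,4S,5R,6S,7E,9E,11E)-5-[(tert-butyldimethylsilyl)oxy]-2,6,10-triethyl-4,8-dimethyl-12-phenyldodeca-2,7,9,11-tetraen-1-ol | CC[C@@H](/C=C(C)/C=C(CC)/C=C/c1ccccc1)[C@H](O[Si](C)(C)C(C)(C)C)[C@@H](C)/C=C(CC)/CO
F3 | step 4 | (4R)-4-benzyl-3-[(2S)-2-[(benzyloxy)methyl]butanoyl]-1,3-oxazolidin-2-one | CC[C@@H](COCc1ccccc1)C(=O)N1[C@H](Cc2ccccc2)COC1=O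
F4 | step 4 | (2R)-2-[(benzyloxy)methyl]butan-1-ol | CC[C@@H](COCc1ccccc1)CO
F5 | step 4 | (2S)-2-[(benzyloxy)methyl]butanal | CC[C@@H](COCc1ccccc1)C=O
F6 | step 4 | (4R)-4-benzyl-3-[(2R,3S,4S)-4-[(benzyloxy)methyl]-3-hydroxy-2-methylhexanoyl]-1,3-oxazolidin-2-one | CC[C@@H](COCc1ccccc1)[C@H](O)[C@@H](C)C(=O)N1[C@H](Cc2ccccc2)COC1=O
F7 | step 4 | (2R,3S,4S)-4-[(benzyloxy)methyl]-3-hydroxy-N-methoxy-N,2-dimethylhexanamide | CC[C@@H](COCc1ccccc1)[C@H](O)[C@@H](C)C(=O)N(C)OC
F8 | step 4 | (2R,3S,4S)-4-[(benzyloxy)methyl]-3-[(tert-butyldimethylsilyl)oxy]-N-methoxy-N,2-dimethylhexanamide | CC[C@@H](COCc1ccccc1)[C@H](O[Si](C)(C)C(C)(C)C)[C@@H](C)C(=O)N(C)OC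
F9 | step 7 | (2R,3S,4S,5E)-8,8-dibromo-3-[(tert-butyldimethylsilyl)oxy]-4-ethyl-N-methoxy-N,2,6-trimethylocta-5,7-dienamide | CC[C@@H](/C=C(C)/C=C(Br)Br)[C@H](O[Si](C)(C)C(C)(C)C)[C@@H](C)C(=O)N(C)OC
F10 | step 7 | (2R,3S,4S,5E,7Z,9E)-8-bromo-3-[(tert-butyldimethylsilyl)oxy]-4-ethyl-N-methoxy-N,2,6-trimethyl-10-phenyldeca-5,7,9-trienamide | CC[C@@H](/C=C(C)/C=C(Br)/C=C/c1ccccc1)[C@H](O[Si](C)(C)C(C)(C)C)[C@@H](C)C(=O)N(C)OC
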